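The C8a–O1 aryl ether bond of ring C is the disconnection on which the route rests. An intramolecular palladium-catalysed C–O coupling joins the free C2 hydroxyl to the C8a triflate of ring A and closes ring C in one operation. It exploits the fact that O1 sits between the aryl carbon C8a and the benzylic C2, whose C2–O bond ionises easily because of the 2'-methoxy-4'-oxygenated ring B. Making O1–C8a never breaks that bond, so the C2 configuration set by ketone reduction survives. The precursor is an open-chain ring A aryl triflate carrying the lavandulyl group between two MOM ethers, a silyl-protected C4 carbinol and the free (S)-C2 carbinol attached to MOM-protected ring B.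

Key step: step 13

Notation: flavanone numbering (O1, C2, C3, C4, C4a, C5 to C8, C8a; ring A the benzo ring, ring B the 2-aryl group, ring C the oxygen ring) is used for open-chain compounds as well; "(S)-lavandulyl" means (2S)-5-methyl-2-(prop-1-en-2-yl)hex-4-en-1-yl.

Remark on the chemistry: the side-chain stereocentre is never touched; its descriptor is R in 6, 7 and 8 and S once its CH2 is bonded to the arene, only because the CIP ranking changes. The target is (2S) at C2 with an (S)-lavandulyl group. Compound 6 is assumed to be purchasable as the single (R)-enantiomer and 13 as the stated isomer.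

Step 1
Reactants: 1 phloroglucinol (benzene-1,3,5-triol)
Product: 2 3,5-bis(methoxymethoxy)phenol
Conditions: MOMCl (2.0 equiv), iPr2NEt, DMF, 0 °C to rt; chromatography to remove mono- and tris-ethers
Reagents that add atoms: chloromethyl methyl ether, COCCl
Why: Williamson-type O-alkylation (MOM protection) of the threefold-symmetric triol is statistical, so two equivalents should give mainly the bis-ether, which is separable because it alone keeps exactly one free hydroxyl.

Step 2
Reactants: 2 3,5-bis(methoxymethoxy)phenol
Product: 3 [3,5-bis(methoxymethoxy)phenoxy]tri(propan-2-yl)silane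
Conditions: TIPSCl, imidazole, DMF, rt
Reagents that add atoms: chlorotri(propan-2-yl)silane, CC(C)[Si](Cl)(C(C)C)C(C)C
Why: Imidazole-promoted O-silylation gives a bulky silyl ether that survives n-BuLi, does not direct lithiation to its own ortho positions and is later removed by fluoride without touching the MOM ethers.

Step 3
Reactants: 3 [3,5-bis(methoxymethoxy)phenoxy]tri(propan-2-yl)silane
Product: 5 [4-iodo-3,5-bis(methoxymethoxy)phenoxy]tri(propan-2-yl)silane, via aryllithium 4 (not isolated)
Conditions: n-BuLi, THF, 0 °C; then I2, −78 °C to rt; aq Na2S2O3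
Reagents that add atoms: iodine, II
Why: Directed ortho-metalation takes place at the carbon flanked by both MOM ethers, which is doubly activated by lithium coordination while the positions next to the bulky silyloxy group are shielded, and iodinolysis places the halide exactly where the side chain is needed.

Step 4
Reactants: 6 (R)-lavandulol
Product: 7 (R)-lavandulyl iodide
Conditions: PPh3, imidazole, I2, CH2Cl2, 0 °C to rt, dark
Reagents that add atoms: iodine, II
Why: The Appel reaction replaces the primary hydroxyl by iodide through SN2 attack at the CH2 carbon, so the neighbouring stereocentre is not involved and keeps its configuration.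

Step 5
Reactants: 7 (R)-lavandulyl iodide; 5 [4-iodo-3,5-bis(methoxymethoxy)phenoxy]tri(propan-2-yl)silane
Product: 9 {3,5-bis(methoxymethoxy)-4-[(S)-lavandulyl]phenoxy}tri(propan-2-yl)silane, via lavandulylzinc iodide 8 (not isolated)
Conditions: 7 (1.5 equiv), Zn dust (activated with Me3SiCl/BrCH2CH2Br), LiCl, THF, 40 °C; then 5, Pd(OAc)2 (3 mol %), SPhos (6 mol %), THF, 50 °C
Reagents that add atoms: none
Why: In this Negishi coupling zinc inserts into the primary C–I bond to give a reagent whose stereocentre is β to the metal and therefore configurationally secure, and Pd/SPhos should join primary alkylzinc halides to doubly ortho-substituted aryl iodides faster than β-hydride elimination, which avoids the E2 elimination that a basic aryllithium would cause on this β-branched iodide.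

Step 6
Reactants: 9 {3,5-bis(methoxymethoxy)-4-[(S)-lavandulyl]phenoxy}tri(propan-2-yl)silane
Product: 10 3,5-bis(methoxymethoxy)-4-[(S)-lavandulyl]phenol
Conditions: Bu4NF, THF, 0 °C
Reagents that add atoms: none
Why: Fluoride-induced cleavage of the aryl silyl ether, driven by the Si–F bond, frees the one phenol whose two ortho positions are constitutionally equivalent, while MOM ethers and alkenes are inert.

Step 7
Reactants: 10 3,5-bis(methoxymethoxy)-4-[(S)-lavandulyl]phenol
Product: 11 6-hydroxy-2,4-bis(methoxymethoxy)-3-[(S)-lavandulyl]benzaldehyde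
Conditions: MgCl2, Et3N, (CH2O)n, MeCN, 80 °C; cold aq citric acid work-up
Reagents that add atoms: paraformaldehyde (as formaldehyde), C=O
Why: In the magnesium-mediated ortho-formylation (Casnati–Skattebøl reaction) phenoxide-bound magnesium delivers formaldehyde only ortho to the free hydroxyl, and because both ortho positions are equivalent and the para position is blocked a single salicylaldehyde is expected.

Step 8
Reactants: 11 6-hydroxy-2,4-bis(methoxymethoxy)-3-[(S)-lavandulyl]benzaldehyde
Product: 12 2-formyl-3,5-bis(methoxymethoxy)-4-[(S)-lavandulyl]phenyl trifluoromethanesulfonate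
Conditions: PhNTf2, Et3N, DMAP (cat.), CH2Cl2, rt
Reagents that add atoms: N-phenylbis(trifluoromethanesulfonimide), O=S(=O)(N(c1ccccc1)S(=O)(=O)C(F)(F)F)C(F)(F)F
Why: O-Sulfonylation of the phenol with a mild triflyl donor turns the future C8a oxygen into a leaving group under conditions that leave the MOM ethers, the alkenes and the aldehyde untouched.

Step 9
Reactants: 13 1-(4-hydroxy-2-methoxyphenyl)ethanone
Product: 14 1-[2-methoxy-4-(methoxymethoxy)phenyl]ethanone
Conditions: MOMCl, iPr2NEt, CH2Cl2, 0 °C to rt
Reagents that add atoms: chloromethyl methyl ether, COCCl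
Why: MOM protection (Williamson-type O-alkylation) of the only phenol removes the acidic proton before enolate formation and matches the ring A protecting groups so that one final deprotection suffices.

Step 10
Reactants: 14 1-[2-methoxy-4-(methoxymethoxy)phenyl]ethanone; 12 2-formyl-3,5-bis(methoxymethoxy)-4-[(S)-lavandulyl]phenyl trifluoromethanesulfonate
Product: 16 2-{1-hydroxy-3-[2-methoxy-4-(methoxymethoxy)phenyl]-3-oxopropyl}-3,5-bis(methoxymethoxy)-4-[(S)-lavandulyl]phenyl trifluoromethanesulfonate (both C4 epimers), via lithium enolate 15 (not isolated)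
Conditions: 14 (1.2 equiv), LiN(iPr)2 (1.15 equiv), THF, −78 °C; then 12 (1.0 equiv), −78 °C; AcOH/THF quench at −78 °C
Reagents that add atoms: none
Why: In this directed aldol addition the preformed kinetic lithium enolate of the methyl ketone adds at low temperature to the non-enolisable aldehyde to form the C3–C4 bond, the new C4 carbinol centre is left uncontrolled because it is oxidised in step 15, and the cold acidic quench forestalls retro-aldol cleavage and dehydration.

Step 11
Reactants: 16 the aldol adduct (both C4 epimers)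
Product: 17 2-{1-[tert-butyl(dimethyl)silyl]oxy-3-[2-methoxy-4-(methoxymethoxy)phenyl]-3-oxopropyl}-3,5-bis(methoxymethoxy)-4-[(S)-lavandulyl]phenyl trifluoromethanesulfonate (both C4 epimers)
Conditions: TBSOTf, 2,6-lutidine, CH2Cl2, −78 to −20 °C
Reagents that add atoms: tert-butyldimethylsilyl trifluoromethanesulfonate, CC(C)(C)[Si](C)(C)OS(=O)(=O)C(F)(F)F
Why: Silylation of the hindered secondary benzylic alcohol with a silyl triflate and a non-nucleophilic pyridine base caps O4, so that neither a β-hydroxy ketone nor a second free hydroxyl is present in the reduction and in the ring closure.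

Step 12
Reactants: 17 the β-silyloxy ketone (both C4 epimers)
Product: 18 2-{(3S)-1-[tert-butyl(dimethyl)silyl]oxy-3-hydroxy-3-[2-methoxy-4-(methoxymethoxy)phenyl]propyl}-3,5-bis(methoxymethoxy)-4-[(S)-lavandulyl]phenyl trifluoromethanesulfonate (both C4 epimers)
Conditions: (R)-2-methyl-CBS-oxazaborolidine (20 mol %), catecholborane (2 equiv), toluene, −78 to −40 °C; MeOH quench
Reagents that add atoms: none
Why: In the Corey–Bakshi–Shibata reduction the (R)-oxazaborolidine binds the ketone with ring B as the large group and directs hydride to one face, which should give the (S)-carbinol at C2 under catalyst control for both C4 epimers, and catecholborane is chosen because it does not hydroborate the lavandulyl alkenes at low temperature.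

Step 13
Reactants: 18 the (3S)-hydroxy aryl triflate (both C4 epimers)
Product: 19 tert-butyl{[(2S)-5,7-bis(methoxymethoxy)-2-[2-methoxy-4-(methoxymethoxy)phenyl]-6-[(S)-lavandulyl]-3,4-dihydro-2H-chromen-4-yl]oxy}dimethylsilane (both C4 epimers)
Conditions: [Pd(allyl)Cl]2 (2.5 mol %), RockPhos (6 mol %), Cs2CO3, 4 Å MS, toluene, 80 °C
Reagents that add atoms: none
Why: Zerovalent palladium carrying the bulky di-tert-butylbiarylphosphine inserts into the C8a–OTf bond to give a divalent arylpalladium species, the C2 hydroxyl binds and is deprotonated by Cs2CO3, and C–O reductive elimination forms O1–C8a and returns zerovalent palladium. The closest known reaction type is the palladium-catalysed intramolecular etherification of aryl halides and sulfonates with secondary alcohols, an established way to chromans. Ring C is closed as a six-membered ring by reductive elimination from a seven-membered palladacycle (Pd, C8a, C4a, C4, C3, C2, O), so the ring oxygen becomes bonded to the arene and no substitution takes place at carbon. No stereocentre is created: only the O–H bond of the C2 carbinol is broken, so the S configuration from step 12 is carried over unchanged, and both C4 epimers are taken on because C4 becomes a carbonyl in step 15. The step needs C–O reductive elimination to beat β-hydride elimination of the secondary palladium alkoxide and S–O cleavage of the triflate, which the bulky electron-rich ligand and the weak carbonate base in toluene are expected to secure. Site selectivity is built into 18, which has one C–OTf bond (fixed when the formyl group was placed ortho to the only free hydroxyl of 10) and one free hydroxyl because O4 is silylated.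

Step 14
Reactants: 19 the 4-silyloxychroman (both C4 epimers)
Product: 20 (2S)-5,7-bis(methoxymethoxy)-2-[2-methoxy-4-(methoxymethoxy)phenyl]-6-[(S)-lavandulyl]-3,4-dihydro-2H-chromen-4-ol (both C4 epimers)
Conditions: Bu4NF, THF, 0 °C to rt
Reagents that add atoms: none
Why: Fluoride-mediated desilylation frees the C4 hydroxyl of both epimers under non-acidic conditions that spare the MOM ethers and the acid-labile benzylic C–O bonds at C2 and C4.

Step 15
Reactants: 20 the flavan-4-ol (both C4 epimers)
Product: 21 (2S)-5,7-bis(methoxymethoxy)-2-[2-methoxy-4-(methoxymethoxy)phenyl]-6-[(S)-lavandulyl]-2,3-dihydro-4H-chromen-4-one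
Conditions: Dess–Martin periodinane, NaHCO3, CH2Cl2, 0 °C to rt
Reagents that add atoms: none
Why: Dess–Martin oxidation under bicarbonate buffer converts both C4 epimers of the benzylic alcohol into one flavanone without acid or base strong enough to open ring C or epimerise C2.

Step 16
Reactants: 21 the tris-MOM flavanone
Product: 22 (2S)-5,7-dihydroxy-2-(4-hydroxy-2-methoxyphenyl)-6-[(S)-lavandulyl]-2,3-dihydro-4H-chromen-4-one
Conditions: HCl (about 0.5 M in MeOH), MeOH/THF, 25 °C, stopped at full conversion
Reagents that add atoms: none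
Why: Acid-catalysed acetal exchange with methanol removes the three MOM groups, and dilute acid near room temperature is chosen so that neither addition of the 5- or 7-hydroxyl to the lavandulyl alkenes nor ionisation of the C2–O1 bond should compete.

Compound list

1 | phloroglucinol (benzene-1,3,5-triol) | Oc1cc(O)cc(O)c1 | starting material
2 | 3,5-bis(methoxymethoxy)phenol | COCOc1cc(O)cc(OCOC)c1 | intermediate
3 | [3,5-bis(methoxymethoxy)phenoxy]tri(propan-2-yl)silane | COCOc1cc(OCOC)cc(O[Si](C(C)C)(C(C)C)C(C)C)c1 | intermediate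
4 | {2,6-bis(methoxymethoxy)-4-[tri(propan-2-yl)silyloxy]phenyl}lithium | [Li]c1c(OCOC)cc(O[Si](C(C)C)(C(C)C)C(C)C)cc1OCOC | intermediate
5 | [4-iodo-3,5-bis(methoxymethoxy)phenoxy]tri(propan-2-yl)silane | Ic1c(OCOC)cc(O[Si](C(C)C)(C(C)C)C(C)C)cc1OCOC | intermediate
6 | (R)-lavandulol, (2R)-5-methyl-2-(prop-1-en-2-yl)hex-4-en-1-ol | C=C(C)[C@@H](CC=C(C)C)CO | starting material
7 | (R)-lavandulyl iodide, (3R)-3-(iodomethyl)-2,6-dimethylhepta-1,5-diene | C=C(C)[C@@H](CC=C(C)C)CI | intermediate
8 | [(2R)-5-methyl-2-(prop-1-en-2-yl)hex-4-en-1-yl]zinc iodide | C=C(C)[C@@H](CC=C(C)C)C[Zn]I | intermediate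
9 | {3,5-bis(methoxymethoxy)-4-[(2S)-5-methyl-2-(prop-1-en-2-yl)hex-4-en-1-yl]phenoxy}tri(propan-2-yl)silane | C=C(C)[C@@H](CC=C(C)C)Cc1c(OCOC)cc(O[Si](C(C)C)(C(C)C)C(C)C)cc1OCOC | intermediate
10 | 3,5-bis(methoxymethoxy)-4-[(2S)-5-methyl-2-(prop-1-en-2-yl)hex-4-en-1-yl]phenol | C=C(C)[C@@H](CC=C(C)C)Cc1c(OCOC)cc(O)cc1OCOC | intermediate
11 | 6-hydroxy-2,4-bis(methoxymethoxy)-3-[(2S)-5-methyl-2-(prop-1-en-2-yl)hex-4-en-1-yl]benzaldehyde | C=C(C)[C@@H](CC=C(C)C)Cc1c(OCOC)cc(O)c(C=O)c1OCOC | intermediate
12 | 2-formyl-3,5-bis(methoxymethoxy)-4-[(2S)-5-methyl-2-(prop-1-en-2-yl)hex-4-en-1-yl]phenyl trifluoromethanesulfonate | C=C(C)[C@@H](CC=C(C)C)Cc1c(OCOC)cc(OS(=O)(=O)C(F)(F)F)c(C=O)c1OCOC | intermediate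
13 | 1-(4-hydroxy-2-methoxyphenyl)ethanone | CC(=O)c1ccc(O)cc1OC | starting material
14 | 1-[2-methoxy-4-(methoxymethoxy)phenyl]ethanone | CC(=O)c1ccc(OCOC)cc1OC | intermediate
15 | lithium 1-[2-methoxy-4-(methoxymethoxy)phenyl]ethenolate | C=C(O[Li])c1ccc(OCOC)cc1OC | intermediate
16 | 2-{1-hydroxy-3-[2-methoxy-4-(methoxymethoxy)phenyl]-3-oxopropyl}-3,5-bis(methoxymethoxy)-4-[(2S)-5-methyl-2-(prop-1-en-2-yl)hex-4-en-1-yl]phenyl trifluoromethanesulfonate, both C4 epimers | C=C(C)[C@@H](CC=C(C)C)Cc1c(OCOC)cc(OS(=O)(=O)C(F)(F)F)c(c1OCOC)C(O)CC(=O)c1ccc(OCOC)cc1OC | intermediate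
17 | 2-{1-[tert-butyl(dimethyl)silyl]oxy-3-[2-methoxy-4-(methoxymethoxy)phenyl]-3-oxopropyl}-3,5-bis(methoxymethoxy)-4-[(2S)-5-methyl-2-(prop-1-en-2-yl)hex-4-en-1-yl]phenyl trifluoromethanesulfonate, both C4 epimers | C=C(C)[C@@H](CC=C(C)C)Cc1c(OCOC)cc(OS(=O)(=O)C(F)(F)F)c(c1OCOC)C(O[Si](C)(C)C(C)(C)C)CC(=O)c1ccc(OCOC)cc1OC | intermediate
18 | 2-{(3S)-1-[tert-butyl(dimethyl)silyl]oxy-3-hydroxy-3-[2-methoxy-4-(methoxymethoxy)phenyl]propyl}-3,5-bis(methoxymethoxy)-4-[(2S)-5-methyl-2-(prop-1-en-2-yl)hex-4-en-1-yl]phenyl trifluoromethanesulfonate, both C4 epimers | C=C(C)[C@@H](CC=C(C)C)Cc1c(OCOC)cc(OS(=O)(=O)C(F)(F)F)c(c1OCOC)C(O[Si](C)(C)C(C)(C)C)C[C@@H](c1ccc(OCOC)cc1OC)O | intermediate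
19 | tert-butyl{[(2S)-5,7-bis(methoxymethoxy)-2-[2-methoxy-4-(methoxymethoxy)phenyl]-6-[(2S)-5-methyl-2-(prop-1-en-2-yl)hex-4-en-1-yl]-3,4-dihydro-2H-chromen-4-yl]oxy}dimethylsilane, both C4 epimers | C=C(C)[C@@H](CC=C(C)C)Cc1c(OCOC)cc2c(c1OCOC)C(O[Si](C)(C)C(C)(C)C)C[C@@H](c1ccc(OCOC)cc1OC)O2 | intermediate
20 | (2S)-5,7-bis(methoxymethoxy)-2-[2-methoxy-4-(methoxymethoxy)phenyl]-6-[(2S)-5-methyl-2-(prop-1-en-2-yl)hex-4-en-1-yl]-3,4-dihydro-2H-chromen-4-ol, both C4 epimers | C=C(C)[C@@H](CC=C(C)C)Cc1c(OCOC)cc2c(c1OCOC)C(O)C[C@@H](c1ccc(OCOC)cc1OC)O2 | intermediate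
21 | (2S)-5,7-bis(methoxymethoxy)-2-[2-methoxy-4-(methoxymethoxy)phenyl]-6-[(2S)-5-methyl-2-(prop-1-en-2-yl)hex-4-en-1-yl]-2,3-dihydro-4H-chromen-4-one | C=C(C)[C@@H](CC=C(C)C)Cc1c(OCOC)cc2c(c1OCOC)C(=O)C[C@@H](c1ccc(OCOC)cc1OC)O2 | intermediate
22 | (2S)-5,7-dihydroxy-2-(4-hydroxy-2-methoxyphenyl)-6-[(2S)-5-methyl-2-(prop-1-en-2-yl)hex-4-en-1-yl]-2,3-dihydro-4H-chromen-4-one | C=C(C)[C@@H](CC=C(C)C)Cc1c(O)cc2c(c1O)C(=O)C[C@@H](c1ccc(O)cc1OC)O2 | target

Total step count: 16. Longest linear sequence: 14 steps (steps 1 to 3, 5 to 8 and 10 to 16, from phloroglucinol).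

Steps most likely to fail

Step 13. β-Hydride elimination from the palladium alkoxide (which would oxidise the C2 carbinol and reduce the triflate to C8a–H), base-induced S–O cleavage of the triflate, or migration of the silyl group from O4 to O2 may outrun C–O reductive elimination. The fallback sets out from 17 and comes back at 19; it closes ring C at O1–C2 with inversion instead. Ketone 17 would be reduced as in step 12 but with (S)-2-methyl-CBS-oxazaborolidine, giving the C2-epimeric (3R)-carbinol triflate F1. Et4NOH in dioxane would then cleave the triflate S–O bond to give the phenol F2. An intramolecular Mitsunobu etherification (PPh3, diisopropyl azodicarboxylate, toluene, 0 °C) would displace the activated benzylic hydroxyl by the C8a oxygen with inversion and give (2S)-19. The price is possible partial ionisation at C2 during the displacement, which is why this closure is only the reserve.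

Step 16. Protonation of the isopropenyl or prenyl double bond followed by capture by the neighbouring 5- or 7-hydroxyl or by methanol, double-bond migration through the side-chain stereocentre, or acid-induced opening of the C2–O1 bond with loss of configuration at C2 may compete with acetal cleavage. The fallback sets out from 21 and comes back at 22. Me3SiOTf and 2,2'-bipyridyl in MeCN at 0 °C would exchange each aryl MOM ether for an aryl silyl ether without free acid, giving the tris(trimethylsilyl) ether F3. Water at room temperature would then hydrolyse it to 22.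

Step 5. Slow transmetalation or reductive elimination at the doubly ortho-substituted arylpalladium centre may allow β-hydride elimination with isomerisation of the alkyl group, protodezincation, or reduction of the aryl iodide. The fallback sets out from 3 and 6 and comes back at 9; it reverses the polarity of the coupling. Alcohol 6 would be converted with Tf2O and 2,6-lutidine in CH2Cl2 at −78 °C into (R)-lavandulyl triflate F4. This would be added cold to aryllithium 4, made from 3 as in step 3 but in Et2O, so that SN2 alkylation at −78 °C outpaces elimination and gives 9 directly.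

Further compounds

F1 | step 13 | 2-{(3R)-1-[tert-butyl(dimethyl)silyl]oxy-3-hydroxy-3-[2-methoxy-4-(methoxymethoxy)phenyl]propyl}-3,5-bis(methoxymethoxy)-4-[(2S)-5-methyl-2-(prop-1-en-2-yl)hex-4-en-1-yl]phenyl trifluoromethanesulfonate, both C4 epimers | C=C(C)[C@@H](CC=C(C)C)Cc1c(OCOC)cc(OS(=O)(=O)C(F)(F)F)c(c1OCOC)C(O[Si](C)(C)C(C)(C)C)C[C@H](c1ccc(OCOC)cc1OC)O
F2 | step 13 | (1R)-3-[tert-butyl(dimethyl)silyl]oxy-3-{6-hydroxy-2,4-bis(methoxymethoxy)-3-[(2S)-5-methyl-2-(prop-1-en-2-yl)hex-4-en-1-yl]phenyl}-1-[2-methoxy-4-(methoxymethoxy)phenyl]propan-1-ol, both C4 epimers | C=C(C)[C@@H](CC=C(C)C)Cc1c(OCOC)cc(O)c(c1OCOC)C(O[Si](C)(C)C(C)(C)C)C[C@H](c1ccc(OCOC)cc1OC)O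
F3 | step 16 | (2S)-2-[2-methoxy-4-(trimethylsilyloxy)phenyl]-6-[(2S)-5-methyl-2-(prop-1-en-2-yl)hex-4-en-1-yl]-5,7-bis(trimethylsilyloxy)-2,3-dihydro-4H-chromen-4-one | C=C(C)[C@@H](CC=C(C)C)Cc1c(O[Si](C)(C)C)cc2c(c1O[Si](C)(C)C)C(=O)C[C@@H](c1ccc(O[Si](C)(C)C)cc1OC)O2
F4 | step 5 | (R)-lavandulyl triflate, (2R)-5-methyl-2-(prop-1-en-2-yl)hex-4-en-1-yl trifluoromethanesulfonate | C=C(C)[C@@H](CC=C(C)C)COS(=O)(=O)C(F)(F)F
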